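## Structural features

The target is a germacranolide: a ten-membered carbocycle (C1–C10) fused along C6–C7 to a butenolide (O–C6–C7=C11–C12). C7 is therefore an atom of both rings, and the tetrasubstituted C7=C11 olefin lies inside the lactone. C11 carries the acetoxymethyl arm C13, C8 carries an (E)-2-methylbut-2-enoate (tiglate), C10 carries the exocyclic methylene C14 conjugated with the C1 ketone, and C4–C5 is a trisubstituted epoxide with the methyl C15 on C4. Three stereocentres are contiguous (C4 R, C5 R, C6 S) and the fourth, C8 (S), sits on the other flank of C7. In the extended C4–C7 chain the C6 oxygen is syn to the epoxide oxygen. The fragile groups are the epoxide (acid), C6–H (γ to the lactone carbonyl and next to the epoxide, so base opens the epoxide through the furanolate), the C13 acetate (allylic to an electron-poor olefin), the α-methylene ketone (Michael acceptor) and the tiglate. The real difficulty is closing a ten-membered ring at a tetrasubstituted olefin carbon flanked by two oxygenated stereocentres, with C6 formed in the sense that open-chain additions to epoxy aldehydes normally disfavour. The key step exploits the cis relation of the C6 oxygen and the C12 carbonyl across C7=C11: bonding C7 to an aldehyde carbon C6 closes the carbocycle and leaves a metal alkoxide placed to close the lactone.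

## Logic of the disconnections

**32 to 31 and 30.** No skeletal bond is cut; the C1 carbonyl is traced to the carbinol 31 and its silyl ether 30. The reason is that a C1 ketone in the open chain would sit 1,5 to the nucleophilic C7 (five-membered closure), and the α-methylene ketone is a Michael acceptor that divalent chromium can reduce. The gain is a ring-closing substrate with a single carbonyl electrophile. The demand is a fluoride deprotection and a neutral oxidation that spare the epoxide, the allylic acetate and C6–H; the C1 configuration need not be controlled.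

**30 to 27.** Two bonds are cut together: C6–C7 (carbocycle) and O–C12 (lactone). They are cut here because C7 is common to both rings and the C6 oxygen is cis to C12, so one carbonyl addition can trigger both closures. The gain is large: both rings and the C6 stereocentre disappear, and 27 is an open chain carrying the other three stereocentres and both acyl groups. The demand is a nucleophile at a tetrasubstituted olefin carbon, formed with retention of geometry beside an aldehyde, an epoxide and three esters, that closes a ten-membered ring and gives 6S.

**27 to 26 to 25.** Only the oxidation level and protection of C6 change. The α,β-epoxy aldehyde is too labile to carry, so it is revealed in the last two operations before ring closure. The demand is neutral conditions for both the ether cleavage and the oxidation.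

**25 to 23 and 24, 23 to 22, 22 to 21.** The acyl C–O bonds at O8 and O13 are cut, then both O–Si bonds. An acyloxymethyl group on C11 cannot coexist with the β-keto ester (loss of carboxylate by E1cB), and a tiglate would not survive the organolithium and enolate steps, so both esters come after the enol triflate. The gain is a set of earlier intermediates with C12 as the only ester. The demand is primary-over-secondary acetylation, acylation of a hindered secondary alcohol, and removal of two triethylsilyl groups beside a tert-butyldimethylsilyl ether.

**21 to 19 (through 20).** The O–S bond of the enol triflate is cut. The β-keto ester is the natural precursor, and the olefin geometry becomes a question of enolate geometry. The demand is a chelated enolate, so that sulfonylation places the triflate cis to C12, and a sulfonylating agent that leaves the epoxide and ethers alone.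

**19 to 18 to 14 and 16 (through 17); 16 to 15.** C7–C11 is cut after adjusting C7 to the carbinol level (aldol retron). This joins the C11–C13 unit as a commercial three-carbon ester; addition to an aldehyde followed by oxidation is more dependable on this substrate than a direct ester condensation. The demand is that the β-silyloxy ester enolate adds before it eliminates; the two transient stereocentres need no control.

**14 to 12 (through 13).** The C7 aldehyde is traced to a primary triethylsilyl ether. One silylating agent thus protects both hydroxyls of the C7–C8 diol, and the primary one is later oxidised directly. The demand is an oxidative cleavage selective for the primary triethylsilyl ether.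

**12 to 9 and 5 (through 10 and 11).** C1–C10 is cut. It divides the chain into two small pieces and is placed before the enol triflate exists, because nickel could not tell a second alkenyl electrophile from the first. The demand is that the alkenyllithium adds to the aldehyde and not to the epoxide, and that the new alkoxide is capped in the same flask.

**9 to 8 to 7 to 6.** The O–Si bonds, the C10–Br bond and C9–C10 are cut. C8 comes from the chiral pool in 6, and the two-carbon nucleophile supplies C10 and C14. A four-carbon hydroxy diacid could supply C7–C10 but has no carbon for C14 and would need extra steps to turn a carboxyl into the bromoalkene. The demand is epoxide opening at the terminal carbon and Markovnikov addition of HBr.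

**5 to 3 (through 4), 3 to 2, 2 to 1.** The C1 aldehyde comes from cleavage of the distal trisubstituted olefin, then the benzyl ether and the epoxide C–O bonds are cut. 1 already holds C1–C6 and C15 with the E-olefin needed for the trans epoxide. The demand is reagent-controlled epoxidation of the allylic alcohol and an olefin cleavage that spares the anisyl ring.

## Other disconnections considered

**Alternative 1:** The cut is C2–C3, read as a retro-Claisen rearrangement. The ten-membered α-methylene ketone A1 comes from the eight-membered cyclic enol ether A2, in which the ring oxygen joins C1 and C5, C1 and C10 carry exocyclic methylenes and C5 carries the isopropenyl group (C3, C4, C15). Forward, heating A2 sends the allyl vinyl ether through a chair-like [3,3] shift: C2–C3 forms, C5–O breaks, and the ring grows by two atoms to give A1 with the C1 ketone, the C10 methylene and the (4E)-olefin.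
- In its favour: the medium ring arises by a unimolecular pericyclic ring expansion with no high dilution and no organometallic reagent. On entropy of ring formation and on mechanistic predictability it is better than the chosen plan.
- It is also better in delivering the C1 ketone and C10 methylene directly, and in having C6 set before the ring exists. For C8 the two plans are equal.
- Against it here: A1 is far from the target. The 4,5-epoxide must be added late with face and site selectivity among three olefins. The two arms of the dioxane on C11 must be told apart and one raised to the acid level. Both silyl ethers must be exchanged for the lactone and the tiglate.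
- A2 itself needs an eight-membered lactone and its methylenation (for example Cp2TiMe2) next to a diene.
- Comparison: the alternative solves the ring but postpones every oxygen function (about eight to ten operations after the key step, against two). The chosen plan closes ring and lactone with all functionality in place, so it is better on step economy.

**Alternative 2:** The cut is C3–C4. The seco compound A4 carries a pinacol boronate on C3 and an (E)-iodoalkene at C4, with the butenolide, tiglate and acetate in place and C1 as a silyl ether. Forward, PdCl2(dppf) with K3PO4 couples sp3 C3 with sp2 C4 and closes the ring to the cyclodecadiene A3.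
- In its favour: the bond formed creates no stereocentre and the olefin geometry is inherited from the iodide. The ring closes at unhindered carbons, which is better than closure at a tetrasubstituted olefin carbon.
- C6 and the butenolide are made earlier between fragments, where epimers can be separated. This is better than the chosen plan for C6.
- The metal is catalytic, which is better than ten equivalents of a chromium salt.
- Against it here: pinacol alkylboronates transmetalate slowly and need strong base, while C6–H of A4 and A3 is both allylic and γ to the lactone carbonyl. Zerovalent palladium is also exposed to the C13 acetate, an allylic ester on an electron-poor olefin that ionises readily.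
- After A3 come desilylation, oxidation and a late epoxidation of the 4,5-olefin under substrate control (three steps against two). The chosen plan fixes C4 and C5 by reagent control at the start.
- Making A4 needs a chemoselective hydroboration beside the C10 methylene and the tiglate. Overall step count is comparable.

**Alternative 3:** The cut is C1–C10. The ynal A6 carries the C1 aldehyde and the terminal C10≡C14 alkyne, with the butenolide, epoxide, tiglate and acetate complete. Forward, bis(1,5-cyclooctadiene)nickel with a bulky N-heterocyclic carbene and Et3SiH couples the aldehyde to the internal alkyne carbon and gives the silyl-protected 2-methylene carbinol A5.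
- In its favour: the reacting groups are a plain alkyne and a plain aldehyde, easier to carry than an enol triflate. This is better than the chosen plan.
- All four stereocentres exist before ring closure, and the only new one (C1) is erased by oxidation. This is better than setting C6 in the ring closure.
- Two steps remain after A5, equal to the chosen plan.
- Against it here: the exo mode (ten-membered ring, 1,1-disubstituted olefin) competes with the endo mode (eleven-membered ring, E-olefin) and rests on ligand bulk alone.
- Zerovalent nickel bearing a strong donor ligand meets an allylic acetate, an allylic lactone C–O bond and two enoates, all known partners for it. In the chosen plan nickel is present in trace amount without a donor ligand.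
- A6 still needs the C6–C7 bond and lactone to be made between fragments, where an open-chain addition to the epoxy aldehyde is expected to favour the wrong C6 epimer.

Key step: step 18

Remark: atoms are numbered as in the germacrane skeleton of the target (C1 ketone carbon, C4–C5 epoxide, C6 lactone carbinol, C7=C11 olefin, C8 tiglate carbon, C10=C14 methylene, C12 lactone carbonyl, C13 acetoxymethyl, C15 methyl).
Remark: the open-chain substrate of the ring closure carries C1 as a silyl ether, not a ketone; from step 7 to step 19 C1 is carried as both carbinol epimers (no descriptor in the SMILES) and step 20 converts both into the ketone.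
Remark: C14 cannot come from a four-carbon hydroxy diacid; here C7–C9 come from (R)-glycidol and C10 and C14 from acetylide.

## Steps

Step 1
Reactants: 1 geraniol
Product: 2 (2R,3R)-2,3-epoxygeraniol
Conditions: Ti(OiPr)4 (5 mol %), D-(−)-diisopropyl tartrate (6 mol %), t-BuOOH, 4 Å molecular sieves, CH2Cl2, −20 °C
Reagents that add atoms: tert-butyl hydroperoxide, CC(C)(C)OO
Why: Sharpless asymmetric epoxidation; the allylic hydroxyl binds the titanium tartrate, and the D-(−)-tartrate delivers oxygen to the face that gives the 2R,3R epoxide (C5 and C4 of the target), while the remote trisubstituted olefin is not touched.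

Step 2
Reactants: 2 (2R,3R)-2,3-epoxygeraniol
Product: 3 (2R,3R)-2,3-epoxygeranyl 4-methoxybenzyl ether
Conditions: NaH, 4-MeOC6H4CH2Cl, Bu4NI (cat.), THF–DMF, 0 °C to rt
Reagents that add atoms: 4-methoxybenzyl chloride, COc1ccc(CCl)cc1
Why: Williamson etherification of the primary alkoxide; Payne rearrangement would give a terminal epoxide with a slowly alkylated tertiary alkoxide, so the primary ether should form. The ether is chosen because it is removed later by neutral oxidation.

Step 3
Reactants: 3 (2R,3R)-2,3-epoxygeranyl 4-methoxybenzyl ether
Product: 5 3-[(2R,3R)-3-(4-methoxybenzyloxymethyl)-2-methyloxiran-2-yl]propanal, via ozonide 4 (not isolated)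
Conditions: O3, CH2Cl2, −78 °C (Sudan Red 7B end point); then PPh3, −78 °C to rt
Reagents that add atoms: ozone, [O-][O+]=O
Why: Ozonolysis with reductive work-up; the electron-rich trisubstituted olefin reacts far faster than the anisyl ring, and the dye end point guards the benzyl ether against over-oxidation.

Step 4
Reactants: 6 (R)-glycidol
Product: 7 (S)-pent-4-yne-1,2-diol
Conditions: LiC≡CH·H2NCH2CH2NH2 (2.5 equiv), DMSO, 0 °C to rt; H2O
Reagents that add atoms: lithium acetylide–ethylenediamine complex, [Li+].[C-]#C.NCCN
Why: SN2 opening of the epoxide at its terminal carbon by acetylide; the stereocentre (later C8, S) is not a reacting centre, and the Payne rearrangement of glycidol is degenerate, so it cannot erode the configuration.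

Step 5
Reactants: 7 (S)-pent-4-yne-1,2-diol
Product: 8 (S)-4-bromopent-4-ene-1,2-diol
Conditions: Et4NBr, HBr (1.1 equiv), CH2Cl2, 0 to 40 °C
Reagents that add atoms: hydrogen bromide, Br
Why: Markovnikov hydrobromination of a terminal alkyne by tetraethylammonium hydrogen dibromide, a known route to 2-bromoalk-1-enes that tolerates free hydroxyl groups; limiting the HBr should prevent the geminal dibromide.

Step 6
Reactants: 8 (S)-4-bromopent-4-ene-1,2-diol
Product: 9 (S)-4-bromo-1,2-bis(triethylsilyloxy)pent-4-ene
Conditions: Et3SiCl (2.3 equiv), imidazole, DMF, 0 °C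
Reagents that add atoms: chlorotriethylsilane, CC[Si](Cl)(CC)CC
Why: Silyl ether formation at both hydroxyls; the primary ether (C7) is the one oxidised directly in step 8 and the secondary one (C8) lasts until step 13.

Step 7
Reactants: 9 (S)-4-bromo-1,2-bis(triethylsilyloxy)pent-4-ene; 5 3-[(2R,3R)-3-(4-methoxybenzyloxymethyl)-2-methyloxiran-2-yl]propanal
Product: 12 coupled C6–C1–C10–C7 chain (C1 tert-butyldimethylsilyl ether, both epimers; 4R,5R-epoxide; C6 4-methoxybenzyl ether; C7 and 8S triethylsilyl ethers; C10=C14 methylene), via alkenyllithium 10 (not isolated), via lithium alkoxide 11 (not isolated)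
Conditions: 9, t-BuLi (2.05 equiv), Et2O, −78 °C; then 5, −78 °C; then t-BuMe2SiOTf (1.2 equiv), −78 to −40 °C; Et3N, aq. NaHCO3
Reagents that add atoms: tert-butyldimethylsilyl trifluoromethanesulfonate, CC(C)(C)[Si](C)(C)OS(=O)(=O)C(F)(F)F
Why: Bromine–lithium exchange followed by 1,2-addition of the alkenyllithium to the aldehyde forms C1–C10, the aldehyde being far more reactive than the trisubstituted epoxide at −78 °C. The alkoxide is silylated in the same flask so that the free 1-hydroxy-4,5-epoxide, which could close to a tetrahydrofuran at C4, is never handled. No control at C1 is expected or needed.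

Step 8
Reactants: 12 coupled chain with C7 primary triethylsilyl ether
Product: 14 C7 aldehyde (8S α-triethylsilyloxy aldehyde; rest as 12), via alkoxysulfonium chloride 13 (not isolated)
Conditions: (COCl)2 (4 equiv), DMSO (8 equiv), CH2Cl2, −78 to −30 °C; then Et3N, −78 to 0 °C
Reagents that add atoms: none
Why: Swern oxidation run on the silyl ether: activated DMSO cleaves the unhindered primary triethylsilyl ether and oxidises it to the aldehyde, while secondary silyl ethers, the benzyl ether and the epoxide are inert at this temperature. The aldehyde is used at once so that C8 does not epimerise.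

Step 9
Reactants: 15 methyl 3-hydroxypropanoate
Product: 16 methyl 3-(triethylsilyloxy)propanoate
Conditions: Et3SiCl, imidazole, CH2Cl2, 0 °C
Reagents that add atoms: chlorotriethylsilane, CC[Si](Cl)(CC)CC
Why: Silyl ether formation; a silyl ether and not an acetate is carried on C13 through the enolate steps because a silanolate is a poor leaving group for β-elimination.

Step 10
Reactants: 16 methyl 3-(triethylsilyloxy)propanoate; 14 C7 aldehyde
Product: 18 β-hydroxy ester (C7 carbinol and C11 as mixtures; C12 methyl ester; C13 triethylsilyl ether), via lithium enolate 17 (not isolated)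
Conditions: LiN(iPr)2, THF, −78 °C, 20 min; then 14, −78 °C; AcOH in THF, −78 °C
Reagents that add atoms: none
Why: Aldol addition of the ester enolate to the aldehyde forms C7–C11; at −78 °C addition should outrun loss of silanolate from 17. The two new stereocentres are left uncontrolled because steps 11 and 12 erase them.

Step 11
Reactants: 18 β-hydroxy ester
Product: 19 β-keto ester (C7 ketone; C11 mixture)
Conditions: Dess–Martin periodinane, NaHCO3, CH2Cl2, 0 °C to rt
Reagents that add atoms: none
Why: Dess–Martin oxidation of the secondary alcohol under buffered conditions gives the formal Claisen condensation product without base, so C8 should keep its configuration and the silyloxymethyl group should stay on C11.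

Step 12
Reactants: 19 β-keto ester
Product: 21 (Z)-enol triflate (C7 triflate cis to C12 methyl ester; C8 cis to C13), via sodium enolate 20 (not isolated)
Conditions: NaH, toluene–THF (10:1), 0 °C; then N-(5-chloro-2-pyridyl)bis(trifluoromethanesulfonimide), 0 °C to rt
Reagents that add atoms: N-(5-chloropyridin-2-yl)bis(trifluoromethanesulfonyl)imide, FC(F)(F)S(=O)(=O)N(c1ccc(Cl)cn1)S(=O)(=O)C(F)(F)F
Why: O-sulfonylation of a β-keto ester enolate; in a weakly coordinating medium the sodium ion bridges both carbonyl oxygens, which holds the C7 oxygen cis to C12, so triflation should give the Z olefin. The doubly activated C11–H is removed in preference to C8–H, and the triflimide (not Tf2O) spares the epoxide and the ethers.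

Step 13
Reactants: 21 (Z)-enol triflate
Product: 22 C8,C13 diol
Conditions: HF·pyridine, pyridine, THF, 0 °C
Reagents that add atoms: none
Why: Buffered fluoride desilylation; the two triethylsilyl ethers cleave much faster than the secondary tert-butyldimethylsilyl ether on C1. Any E isomer from step 12 would lactonise here (its C8 hydroxyl is cis to C12) and be separated.

Step 14
Reactants: 22 C8,C13 diol
Product: 23 C13 acetate (C8 hydroxyl free)
Conditions: Ac2O (1.1 equiv), 2,4,6-collidine, CH2Cl2, −20 to 0 °C
Reagents that add atoms: acetic anhydride, CC(=O)OC(C)=O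
Why: Selective acylation of the primary allylic hydroxyl over the hindered secondary C8 hydroxyl; the acetate can be introduced now because C11 no longer bears an acidic hydrogen.

Step 15
Reactants: 23 C13 acetate; 24 tigloyl chloride
Product: 25 C8 tiglate
Conditions: pyridine, DMAP (0.2 equiv), CH2Cl2, 0 °C to rt
Reagents that add atoms: none
Why: DMAP-catalysed acylation of the secondary alcohol; the C8–O bond is not broken, so 8S is retained, and the tiglate is the stable geometric isomer.

Step 16
Reactants: 25 C8 tiglate (C6 4-methoxybenzyl ether)
Product: 26 C6 primary epoxy alcohol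
Conditions: 2,3-dichloro-5,6-dicyano-1,4-benzoquinone, CH2Cl2–pH 7 phosphate buffer, 0 °C
Reagents that add atoms: none
Why: Oxidative cleavage of the 4-methoxybenzyl ether (benzylic hydride abstraction, hydrolysis of the hemiacetal) under neutral conditions that should leave the silyl ether, enol triflate, esters and epoxide intact.

Step 17
Reactants: 26 C6 primary epoxy alcohol
Product: 27 seco epoxy aldehyde (Z)-enol triflate (C6 aldehyde; C1 tert-butyldimethylsilyl ether)
Conditions: Dess–Martin periodinane, NaHCO3, CH2Cl2, 0 °C to rt; used at once
Reagents that add atoms: none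
Why: Dess–Martin oxidation of the primary alcohol to the epoxy aldehyde without acid or base, so C5 is not enolised and the epoxide is not opened.

Step 18
Reactants: 27 seco epoxy aldehyde (Z)-enol triflate
Product: 30 ten-membered butenolide with C1 tert-butyldimethylsilyl ether (4R,5R,6S,8S), via alkenylchromium 28 (not isolated), via chromium alkoxide 29 (not isolated)
Conditions: CrCl2 (10 equiv), NiCl2 (0.2 equiv), degassed DMF, 27 added by syringe pump over 12 h to 2 mM, 23 °C; aq. NH4Cl–EDTA
Reagents that add atoms: none
Why: Nozaki–Hiyama–Kishi reaction run as a double ring closure. CrCl2 reduces NiCl2 to zerovalent nickel, which inserts into the C7–O bond of the electron-poor enol triflate with retention of geometry; transmetalation to trivalent chromium gives alkenylchromium 28 and returns divalent nickel. 28 adds 1,2 to the C6 aldehyde in a 10-exo-trig closure to give the chromium alkoxide 29. In 29 the alkoxide is held cis to the C12 methyl ester across the tetrasubstituted olefin and closes the butenolide by 5-exo-trig acyl substitution with loss of methoxide. The closest known reaction type is the CrCl2/NiCl2 coupling of β-triflyloxy acrylates with aldehydes with spontaneous lactonisation, together with intramolecular couplings of this kind to medium rings. The new stereocentre C6 (S) is controlled by the C4/C5 epoxide: trivalent chromium can bridge the aldehyde and epoxide oxygens so that C7 attacks past H5, and the 6S transition state maps onto the low-strain conformation of 4,5-epoxygermacran-6,12-olides with H5 anti to H6. The step needs aldehyde selectivity (secured by masking C1 and by the inertness of esters and epoxide to alkenylchromium), ring closure over oligomerisation (slow addition, high dilution) and retention of the Z geometry (configurationally stable alkenylchromium).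

Step 19
Reactants: 30 ten-membered butenolide with C1 tert-butyldimethylsilyl ether
Product: 31 C1 carbinol (both epimers)
Conditions: HF·pyridine, pyridine, THF, 0 °C to rt
Reagents that add atoms: none
Why: Fluoride cleavage of the secondary silyl ether; the pyridine buffer should keep the epoxide from being opened by HF or by the new C1 hydroxyl, and the acetate, tiglate and butenolide do not react with fluoride.

Step 20
Reactants: 31 C1 carbinol
Product: 32 CNP0225286.1 (target)
Conditions: Dess–Martin periodinane, NaHCO3, CH2Cl2, 0 °C
Reagents that add atoms: none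
Why: Dess–Martin oxidation of the allylic alcohol to the α-methylene ketone; both C1 epimers converge, and the neutral conditions protect C6–H, the epoxide and the allylic acetate.

## Compound list

1 | geraniol | CC(C)=CCC/C(C)=C/CO | starting material
2 | (2R,3R)-2,3-epoxygeraniol, [(2R,3R)-3-methyl-3-(4-methylpent-3-enyl)oxiran-2-yl]methanol | OC[C@H]1O[C@]1(C)CCC=C(C)C | intermediate
3 | (2R,3R)-2,3-epoxygeranyl 4-methoxybenzyl ether | COc1ccc(COC[C@H]2O[C@]2(C)CCC=C(C)C)cc1 | intermediate
4 | secondary ozonide (1,2,4-trioxolane) of 3 at the distal olefin | COc1ccc(COC[C@H]2O[C@]2(C)CCC2OOC(C)(C)O2)cc1 | intermediate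
5 | 3-[(2R,3R)-3-(4-methoxybenzyloxymethyl)-2-methyloxiran-2-yl]propanal (C1 aldehyde, C1–C6 and C15) | COc1ccc(COC[C@H]2O[C@]2(C)CCC=O)cc1 | intermediate
6 | (R)-glycidol | OC[C@@H]1CO1 | starting material
7 | (S)-pent-4-yne-1,2-diol | OC[C@@H](O)CC#C | intermediate
8 | (S)-4-bromopent-4-ene-1,2-diol | OC[C@@H](O)CC(Br)=C | intermediate
9 | (S)-4-bromo-1,2-bis(triethylsilyloxy)pent-4-ene | CC[Si](CC)(CC)OC[C@@H](O[Si](CC)(CC)CC)CC(Br)=C | intermediate
10 | (S)-4,5-bis(triethylsilyloxy)pent-1-en-2-yllithium (C10 alkenyllithium) | [Li]C(=C)C[C@H](O[Si](CC)(CC)CC)CO[Si](CC)(CC)CC | intermediate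
11 | lithium C1 alkoxide of the coupled chain (C1 both epimers) | COc1ccc(COC[C@H]2O[C@]2(C)CCC(O[Li])C(=C)C[C@H](O[Si](CC)(CC)CC)CO[Si](CC)(CC)CC)cc1 | intermediate
12 | coupled chain: C1 tert-butyldimethylsilyl ether (both epimers), 4R,5R-epoxide, C6 4-methoxybenzyl ether, C7 and (8S) triethylsilyl ethers, C10=C14 methylene | COc1ccc(COC[C@H]2O[C@]2(C)CCC(O[Si](C)(C)C(C)(C)C)C(=C)C[C@H](O[Si](CC)(CC)CC)CO[Si](CC)(CC)CC)cc1 | intermediate
13 | C7 alkoxydimethylsulfonium chloride derived from 12 | COc1ccc(COC[C@H]2O[C@]2(C)CCC(O[Si](C)(C)C(C)(C)C)C(=C)C[C@H](O[Si](CC)(CC)CC)CO[S+](C)C)cc1.[Cl-] | intermediate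
14 | C7 aldehyde with (8S) triethylsilyl ether, rest as 12 | COc1ccc(COC[C@H]2O[C@]2(C)CCC(O[Si](C)(C)C(C)(C)C)C(=C)C[C@H](O[Si](CC)(CC)CC)C=O)cc1 | intermediate
15 | methyl 3-hydroxypropanoate | COC(=O)CCO | starting material
16 | methyl 3-(triethylsilyloxy)propanoate | COC(=O)CCO[Si](CC)(CC)CC | intermediate
17 | lithium enolate of 16 | COC(O[Li])=CCO[Si](CC)(CC)CC | intermediate
18 | β-hydroxy ester: C7 carbinol and C11 as mixtures, C12 methyl ester, C13 triethylsilyl ether, rest as 14 | COc1ccc(COC[C@H]2O[C@]2(C)CCC(O[Si](C)(C)C(C)(C)C)C(=C)C[C@H](O[Si](CC)(CC)CC)C(O)C(CO[Si](CC)(CC)CC)C(=O)OC)cc1 | intermediate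
19 | β-keto ester: C7 ketone, C11 mixture | COc1ccc(COC[C@H]2O[C@]2(C)CCC(O[Si](C)(C)C(C)(C)C)C(=C)C[C@H](O[Si](CC)(CC)CC)C(=O)C(CO[Si](CC)(CC)CC)C(=O)OC)cc1 | intermediate
20 | chelated sodium enolate of 19 (C7 oxygen cis to C12) | COc1ccc(COC[C@H]2O[C@]2(C)CCC(O[Si](C)(C)C(C)(C)C)C(=C)C[C@H](O[Si](CC)(CC)CC)/C(O[Na])=C(\CO[Si](CC)(CC)CC)C(=O)OC)cc1 | intermediate
21 | (Z)-enol triflate: C7 triflate cis to C12 methyl ester, C8 and C13 triethylsilyl ethers | COc1ccc(COC[C@H]2O[C@]2(C)CCC(O[Si](C)(C)C(C)(C)C)C(=C)C[C@H](O[Si](CC)(CC)CC)/C(OS(=O)(=O)C(F)(F)F)=C(\CO[Si](CC)(CC)CC)C(=O)OC)cc1 | intermediate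
22 | (Z)-enol triflate C8,C13 diol | COc1ccc(COC[C@H]2O[C@]2(C)CCC(O[Si](C)(C)C(C)(C)C)C(=C)C[C@H](O)/C(OS(=O)(=O)C(F)(F)F)=C(\CO)C(=O)OC)cc1 | intermediate
23 | (Z)-enol triflate C13 acetate, C8 hydroxyl free | COc1ccc(COC[C@H]2O[C@]2(C)CCC(O[Si](C)(C)C(C)(C)C)C(=C)C[C@H](O)/C(OS(=O)(=O)C(F)(F)F)=C(\COC(C)=O)C(=O)OC)cc1 | intermediate
24 | tigloyl chloride, (E)-2-methylbut-2-enoyl chloride | C/C=C(\C)C(Cl)=O | starting material
25 | (Z)-enol triflate C13 acetate C8 tiglate, C6 4-methoxybenzyl ether | COc1ccc(COC[C@H]2O[C@]2(C)CCC(O[Si](C)(C)C(C)(C)C)C(=C)C[C@H](OC(=O)/C(C)=C/C)/C(OS(=O)(=O)C(F)(F)F)=C(\COC(C)=O)C(=O)OC)cc1 | intermediate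
26 | C6 primary epoxy alcohol (4R,5R,8S; C1 silyl ether, both epimers) | OC[C@H]1O[C@]1(C)CCC(O[Si](C)(C)C(C)(C)C)C(=C)C[C@H](OC(=O)/C(C)=C/C)/C(OS(=O)(=O)C(F)(F)F)=C(\COC(C)=O)C(=O)OC | intermediate
27 | seco epoxy aldehyde (Z)-enol triflate: C6 aldehyde, 4R,5S-epoxide, C1 tert-butyldimethylsilyl ether (both epimers), (8S) tiglate, C13 acetate, C12 methyl ester | O=C[C@H]1O[C@]1(C)CCC(O[Si](C)(C)C(C)(C)C)C(=C)C[C@H](OC(=O)/C(C)=C/C)/C(OS(=O)(=O)C(F)(F)F)=C(\COC(C)=O)C(=O)OC | intermediate
28 | C7 alkenylchromium dichloride (trivalent chromium) derived from 27 | O=C[C@H]1O[C@]1(C)CCC(O[Si](C)(C)C(C)(C)C)C(=C)C[C@H](OC(=O)/C(C)=C/C)/C([Cr](Cl)Cl)=C(\COC(C)=O)C(=O)OC | intermediate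
29 | ten-membered ring chromium C6 alkoxide (6S), C12 methyl ester not yet closed | C=C1C[C@H](OC(=O)/C(C)=C/C)/C(=C(\COC(C)=O)C(=O)OC)[C@H](O[Cr](Cl)Cl)[C@H]2O[C@]2(C)CCC1O[Si](C)(C)C(C)(C)C | intermediate
30 | ten-membered butenolide, C1 tert-butyldimethylsilyl ether (4R,5R,6S,8S; C1 both epimers) | C=C1C[C@H](OC(=O)/C(C)=C/C)C2=C(COC(C)=O)C(=O)O[C@@H]2[C@H]2O[C@]2(C)CCC1O[Si](C)(C)C(C)(C)C | intermediate
31 | C1 carbinol of the ten-membered butenolide (4R,5R,6S,8S; C1 both epimers) | C=C1C[C@H](OC(=O)/C(C)=C/C)C2=C(COC(C)=O)C(=O)O[C@@H]2[C@H]2O[C@]2(C)CCC1O | intermediate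
32 | CNP0225286.1, (4R,5R,6S,8S)-13-acetoxy-4,5-epoxy-1-oxo-8-tigloyloxygermacra-7(11),10(14)-dien-12,6-olide | C=C1C[C@H](OC(=O)/C(C)=C/C)C2=C(COC(C)=O)C(=O)O[C@@H]2[C@H]2O[C@]2(C)CCC1=O | target

## Step count and uncertain steps

Total: 20 steps. Longest linear sequence: 16 steps (steps 4–8 and 10–20 from 6; equally steps 1–3, 7, 8 and 10–20 from 1).

**Step 18 (key step).** Three processes are most likely to go wrong.
- Slow ten-membered ring closure, which would let the hindered alkenylchromium be protonated, lose the neighbouring tiglate by β-elimination, or couple between molecules.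
- Poor facial selectivity at C6, because open-chain additions to epoxy aldehydes tend to give the anti isomer.
- Ionisation of the C13 acetate by low-valent nickel.

Fallback (the two carbon–carbon bond formations are exchanged: C6–C7 is made between fragments and the ring is closed at C1–C10). It sets out from 9 and 2 and returns at 31. Without the western chain, 9 is taken through the chemistry of steps 8 and 10–15: Swern oxidation gives (S)-4-bromo-2-(triethylsilyloxy)pent-4-enal F1, addition of 17 gives the hydroxy ester F2, periodinane oxidation gives the keto ester F3, chelation-controlled triflation gives the (Z)-enol triflate F4, buffered HF·pyridine gives the diol F5, acetylation gives the C13 acetate F6, and 24 gives the tiglate F7. Dess–Martin oxidation of 2 gives (2S,3R)-2,3-epoxygeranial F8. F7 and F8 are coupled with CrCl2/NiCl2 in DMF; the electron-poor triflate should react ahead of the unactivated bromoalkene, and lactonisation gives the open-chain butenolide F9, whose C6 epimers can be separated at this stage. Ozonolysis of the only electron-rich olefin of F9 gives the C1 aldehyde F10. An intramolecular CrCl2/NiCl2 coupling of its bromoalkene with this unhindered aldehyde then closes the ring to 31.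

**Step 12.** The chelate may be broken (loss of Z selectivity) or the enolate may lose silanolate from C13 before it is sulfonylated.

Fallback (geometry fixed by a ring, not by a chelate), from 19 back to 22. Buffered HF·pyridine removes both triethylsilyl groups to give the keto diol F11, kept cold and free of base, which would close it to a tetronic acid. tBu2Si(OTf)2 with 2,6-lutidine ties O8 and O13 into the seven-membered di-tert-butylsilylene F12. Enolisation inside this ring can give only the cis olefin, so NaH and the triflimide give the cyclic enol triflate F13 with the triflate cis to the methyl ester. HF·pyridine removes the silylene and gives 22.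

**Step 7.** Migration of the triethylsilyl group from O8 to C10 in the alkenyllithium, or activation of the epoxide by the silyl triflate, would lower the yield of the union.

Fallback, from 9 and 5 back to 12. CrCl2/NiCl2 in DMSO couples the bromoalkene with the aldehyde without an organolithium and gives the C1 carbinol F14, which is silylated at once with t-BuMe2SiCl and imidazole to 12.

**Step 8.** Incomplete or unselective oxidative cleavage of the silyl ethers, or epimerisation of C8 during the amine treatment.

Fallback, from 12 to 14. HF·pyridine with excess pyridine at −10 °C removes the primary triethylsilyl group to give the primary alcohol F15, which is oxidised separately with SO3·pyridine, DMSO and iPr2NEt to 14.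

## Further compounds

F1 | step 18 | (S)-4-bromo-2-(triethylsilyloxy)pent-4-enal | C=C(Br)C[C@H](O[Si](CC)(CC)CC)C=O
F2 | step 18 | methyl (4S)-6-bromo-3-hydroxy-4-(triethylsilyloxy)-2-(triethylsilyloxymethyl)hept-6-enoate (C2, C3 mixtures) | C=C(Br)C[C@H](O[Si](CC)(CC)CC)C(O)C(CO[Si](CC)(CC)CC)C(=O)OC
F3 | step 18 | methyl (4S)-6-bromo-3-oxo-4-(triethylsilyloxy)-2-(triethylsilyloxymethyl)hept-6-enoate | C=C(Br)C[C@H](O[Si](CC)(CC)CC)C(=O)C(CO[Si](CC)(CC)CC)C(=O)OC
F4 | step 18 | methyl (2Z,4S)-6-bromo-4-(triethylsilyloxy)-2-(triethylsilyloxymethyl)-3-(trifluoromethylsulfonyloxy)hepta-2,6-dienoate | C=C(Br)C[C@H](O[Si](CC)(CC)CC)/C(OS(=O)(=O)C(F)(F)F)=C(\CO[Si](CC)(CC)CC)C(=O)OC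
F5 | step 18 | methyl (2Z,4S)-6-bromo-4-hydroxy-2-(hydroxymethyl)-3-(trifluoromethylsulfonyloxy)hepta-2,6-dienoate | C=C(Br)C[C@H](O)/C(OS(=O)(=O)C(F)(F)F)=C(\CO)C(=O)OC
F6 | step 18 | methyl (2Z,4S)-2-(acetoxymethyl)-6-bromo-4-hydroxy-3-(trifluoromethylsulfonyloxy)hepta-2,6-dienoate | C=C(Br)C[C@H](O)/C(OS(=O)(=O)C(F)(F)F)=C(\COC(C)=O)C(=O)OC
F7 | step 18 | methyl (2Z,4S)-2-(acetoxymethyl)-6-bromo-4-tigloyloxy-3-(trifluoromethylsulfonyloxy)hepta-2,6-dienoate | C=C(Br)C[C@H](OC(=O)/C(C)=C/C)/C(OS(=O)(=O)C(F)(F)F)=C(\COC(C)=O)C(=O)OC
F8 | step 18 | (2S,3R)-2,3-epoxygeranial | O=C[C@H]1O[C@]1(C)CCC=C(C)C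
F9 | step 18 | open-chain butenolide: 6S lactone, 4R,5R-epoxide with the isoprenyl chain, (8S) tiglate, C13 acetate, C10 bromoalkene | C=C(Br)C[C@H](OC(=O)/C(C)=C/C)C1=C(COC(C)=O)C(=O)O[C@@H]1[C@H]1O[C@]1(C)CCC=C(C)C
F10 | step 18 | open-chain butenolide C1 aldehyde with C10 bromoalkene | C=C(Br)C[C@H](OC(=O)/C(C)=C/C)C1=C(COC(C)=O)C(=O)O[C@@H]1[C@H]1O[C@]1(C)CCC=O
F11 | step 12 | keto diol: β-keto ester with free C8 and C13 hydroxyls, rest as 19 | COc1ccc(COC[C@H]2O[C@]2(C)CCC(O[Si](C)(C)C(C)(C)C)C(=C)C[C@H](O)C(=O)C(CO)C(=O)OC)cc1
F12 | step 12 | seven-membered di-tert-butylsilylene bridging O8 and O13 of the β-keto ester | COc1ccc(COC[C@H]2O[C@]2(C)CCC(O[Si](C)(C)C(C)(C)C)C(=C)C[C@@H]2O[Si](C(C)(C)C)(C(C)(C)C)OCC(C(=O)OC)C2=O)cc1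
F13 | step 12 | cyclic enol triflate of F12 (C7=C11 inside the seven-membered ring) | COc1ccc(COC[C@H]2O[C@]2(C)CCC(O[Si](C)(C)C(C)(C)C)C(=C)C[C@@H]2O[Si](C(C)(C)C)(C(C)(C)C)OCC(C(=O)OC)=C2OS(=O)(=O)C(F)(F)F)cc1
F14 | step 7 | free C1 carbinol of the coupled chain (both epimers) | COc1ccc(COC[C@H]2O[C@]2(C)CCC(O)C(=C)C[C@H](O[Si](CC)(CC)CC)CO[Si](CC)(CC)CC)cc1
F15 | step 8 | C7 primary alcohol with (8S) triethylsilyl ether, rest as 12 | COc1ccc(COC[C@H]2O[C@]2(C)CCC(O[Si](C)(C)C(C)(C)C)C(=C)C[C@H](O[Si](CC)(CC)CC)CO)cc1
A1 | alternative 1 | (4E)-10(14)-methylene cyclodecenone with C8 tert-butyldimethylsilyl ether, C6 triethylsilyl ether and dioxane on C11 | C=C1C[C@H](O[Si](C)(C)C(C)(C)C)C(=C2COC(C)(C)OC2)[C@H](O[Si](CC)(CC)CC)/C=C(\C)CCC1=O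
A2 | alternative 1 | 2,3-dimethylene-8-isopropenyloxocane (ring oxygen between C1 and C5; C5 drawn arbitrarily) | C=C1O[C@@H](C(C)=C)[C@@H](O[Si](CC)(CC)CC)C(=C2COC(C)(C)OC2)[C@@H](O[Si](C)(C)C(C)(C)C)CC1=C
A3 | alternative 2 | (4E)-cyclodecadiene butenolide, C1 tert-butyldimethylsilyl ether | C=C1C[C@H](OC(=O)/C(C)=C/C)C2=C(COC(C)=O)C(=O)O[C@@H]2/C=C(\C)CC[C@@H]1O[Si](C)(C)C(C)(C)C
A4 | alternative 2 | seco butenolide with C3 pinacol boronate and (E)-C4 iodoalkene | C=C(C[C@H](OC(=O)/C(C)=C/C)C1=C(COC(C)=O)C(=O)O[C@@H]1/C=C(\C)I)[C@H](CCB1OC(C)(C)C(C)(C)O1)O[Si](C)(C)C(C)(C)C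
A5 | alternative 3 | C1 triethylsilyl ether of the 2-methylene carbinol (C1 drawn arbitrarily) | C=C1C[C@H](OC(=O)/C(C)=C/C)C2=C(COC(C)=O)C(=O)O[C@@H]2[C@H]2O[C@]2(C)CC[C@@H]1O[Si](CC)(CC)CC
A6 | alternative 3 | ynal: butenolide with C1 aldehyde and terminal C10≡C14 alkyne | C#CC[C@H](OC(=O)/C(C)=C/C)C1=C(COC(C)=O)C(=O)O[C@@H]1[C@H]1O[C@]1(C)CCC=O
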